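**Plan**

- Retrosynthesis: the three MOM ethers and the two C=N bonds of a protected 1,2-diimine are taken back first. The diimine is then cut at three bonds at once, C1'(ring A)–Ca, Ca–Cb and Cb–C1(ring B), into a ring A aryl bromide, two molecules of tert-butyl isocyanide and a ring B arylaluminium.
- Enabling feature: the vicinal carbonyl carbons Ca (on ring A, the 2-hydroxy-4-methoxyphenyl ring) and Cb (on ring B, the 2,4-dihydroxy-3-prenylphenyl ring) are each a single carbon between two sp2 carbons. Each can therefore be an isocyanide carbon placed between an aryl halide carbon (C1' of ring A) and an aryl metal carbon (C1 of ring B).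
- Forward order: both benzene rings are bought and no ring is formed. Ring B is built up from resorcinol (MOM protection, C2 lithiation and prenylation, C4 lithiation and alumination), ring A from 2-bromo-5-methoxyphenol (MOM protection). The halves are joined through Ca and Cb in step 5, followed by imine hydrolysis and MOM removal.
- Stereochemistry: the target has no stereocentre and its only alkene (prenyl) has no E/Z isomers; the C=N geometry of the diimine disappears on hydrolysis.

Key step: step 5

Remark: the mixed reagent 10 is assumed to hand over its aryl group ahead of an ethyl group, as aryl(dialkyl)aluminium reagents do in palladium-catalysed cross-coupling; 10 is prepared and used as a THF solution.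

**Route**

Step 1
Reactants: 1 resorcinol
Product: 2 1,3-bis(methoxymethoxy)benzene
Conditions: NaH, MOMCl, DMF, 0 °C to rt
Reagents that add atoms: chloromethyl methyl ether (MOMCl), COCCl
Why: Williamson-type O-alkylation of the sodium bis-phenoxide with the reactive α-chloro ether should give the bis-acetal, and the two hydroxyls are equivalent so no selectivity is at stake.

Step 2
Reactants: 2 1,3-bis(methoxymethoxy)benzene; 3 prenyl bromide (1-bromo-3-methylbut-2-ene)
Product: 6 1,3-bis(methoxymethoxy)-2-(3-methylbut-2-enyl)benzene, via 2,6-bis(methoxymethoxy)phenyllithium 4 (not isolated), via 2,6-bis(methoxymethoxy)phenylcopper 5 (not isolated)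
Conditions: n-BuLi, THF, 0 °C; CuI, −40 °C; then 3, −40 °C to rt
Reagents that add atoms: none
Why: Directed ortho-metalation removes the hydrogen flanked by the two OMOM groups, the most acidic ring position, and after transmetallation to copper the aryl group should substitute prenyl bromide at its primary carbon (SN2-type allylic substitution) to give the linear 3-methylbut-2-enyl group.

Step 3
Reactants: 7 2-bromo-5-methoxyphenol
Product: 8 1-bromo-4-methoxy-2-(methoxymethoxy)benzene
Conditions: NaH, MOMCl, DMF, 0 °C to rt
Reagents that add atoms: chloromethyl methyl ether (MOMCl), COCCl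
Why: Williamson-type O-alkylation of the phenoxide, to which the aryl bromide is inert.

Step 4
Reactants: 6 1,3-bis(methoxymethoxy)-2-(3-methylbut-2-enyl)benzene
Product: 10 diethyl[2,4-bis(methoxymethoxy)-3-(3-methylbut-2-enyl)phenyl]aluminium, via 2,4-bis(methoxymethoxy)-3-(3-methylbut-2-enyl)phenyllithium 9 (not isolated)
Conditions: s-BuLi, TMEDA, THF, −78 °C; then Et2AlCl (hexanes), −78 °C to rt
Reagents that add atoms: diethylaluminium chloride, CC[Al](Cl)CC
Why: Directed ortho-metalation, in which the OMOM group at C3 guides s-BuLi/TMEDA to C4 (C6 is the same position by symmetry) under kinetic control ahead of the benzylic–allylic CH2, followed by salt metathesis of the aryllithium with Et2AlCl before it can isomerise.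

Step 5
Reactants: 8 1-bromo-4-methoxy-2-(methoxymethoxy)benzene; 10 diethyl[2,4-bis(methoxymethoxy)-3-(3-methylbut-2-enyl)phenyl]aluminium; 11 tert-butyl isocyanide (two equivalents incorporated)
Product: 12 N,N'-di-tert-butyl-1-[2,4-bis(methoxymethoxy)-3-(3-methylbut-2-enyl)phenyl]-2-[4-methoxy-2-(methoxymethoxy)phenyl]ethane-1,2-diimine
Conditions: Pd(OAc)2 (5 mol%), DPEphos (10 mol%), 11 (2.2 equiv), toluene, 90 °C; 10 (1.3 equiv, THF solution) added over 3 h; non-acidic work-up
Reagents that add atoms: none
Why: Zerovalent palladium, formed from Pd(OAc)2 and DPEphos, should add oxidatively to the C–Br bond of 8; migratory insertion of 11 gives an imidoylpalladium bromide and a second insertion the α-iminoimidoyl complex, which transmetallates with 10 and reductively eliminates, so that C1'(ring A)–Ca, Ca–Cb and Cb–C1(ring B) arise in one operation. The closest known reaction type is the palladium-catalysed three-component coupling of aryl halides, tert-butyl isocyanide and organoaluminium reagents, which delivers 1,2-diimines and, after hydrolysis, 1,2-diketones. No ring closes and no stereocentre is created, and the geometry of the two C=N bonds is irrelevant because both are hydrolysed in step 6. The step needs exactly two insertions and transfer of the aryl rather than an ethyl group from aluminium: the tert-butyl groups disfavour a third insertion, the isocyanide is held to a slight excess over two equivalents, slow addition of 10 keeps transmetallation behind the second insertion, and sp2 groups leave mixed aryl(dialkyl)aluminiums faster than sp3 groups. Because both rings arrive with all their substituents, the electron-rich o-hydroxyaryl diketone is first unveiled only as a robust, fully protected diimine.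

Step 6
Reactants: 12 the N,N'-di-tert-butyl 1,2-diimine
Product: 13 1-[2,4-bis(methoxymethoxy)-3-(3-methylbut-2-enyl)phenyl]-2-[4-methoxy-2-(methoxymethoxy)phenyl]ethane-1,2-dione (tris-MOM licoagrodione)
Conditions: 1 M aq. HCl, THF, 0 °C to rt
Reagents that add atoms: water, O
Why: Acid-catalysed imine hydrolysis, which for protonated N-tert-butyl ketimines should be much faster than ionisation of aryl MOM acetals in cold dilute aqueous acid, so the three MOM groups are expected to stay on.

Step 7
Reactants: 13 tris-MOM licoagrodione
Product: 14 licoagrodione, 1-[2,4-dihydroxy-3-(3-methylbut-2-enyl)phenyl]-2-(2-hydroxy-4-methoxyphenyl)ethane-1,2-dione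
Conditions: 3 M aq. HCl, MeOH, rt to 40 °C
Reagents that add atoms: none
Why: Acid-catalysed solvolysis of the three aryl methoxymethyl acetals (MOM cleavage, the cation being trapped by methanol), run at mild temperature to limit acid-induced cyclisation of the prenyl group onto a neighbouring phenol.

**Compound list**

1 | resorcinol | Oc1cccc(O)c1 | starting material
2 | 1,3-bis(methoxymethoxy)benzene | COCOc1cccc(OCOC)c1 | intermediate
3 | prenyl bromide (1-bromo-3-methylbut-2-ene) | CC(C)=CCBr | starting material
4 | 2,6-bis(methoxymethoxy)phenyllithium (not isolated) | [Li]c1c(OCOC)cccc1OCOC | intermediate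
5 | 2,6-bis(methoxymethoxy)phenylcopper (not isolated) | [Cu]c1c(OCOC)cccc1OCOC | intermediate
6 | 1,3-bis(methoxymethoxy)-2-(3-methylbut-2-enyl)benzene | COCOc1cccc(OCOC)c1CC=C(C)C | intermediate
7 | 2-bromo-5-methoxyphenol | COc1ccc(Br)c(O)c1 | starting material
8 | 1-bromo-4-methoxy-2-(methoxymethoxy)benzene | COCOc1cc(OC)ccc1Br | intermediate
9 | 2,4-bis(methoxymethoxy)-3-(3-methylbut-2-enyl)phenyllithium (not isolated) | [Li]c1ccc(OCOC)c(CC=C(C)C)c1OCOC | intermediate
10 | diethyl[2,4-bis(methoxymethoxy)-3-(3-methylbut-2-enyl)phenyl]aluminium (used as THF solution) | CC[Al](CC)c1ccc(OCOC)c(CC=C(C)C)c1OCOC | intermediate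
11 | tert-butyl isocyanide | CC(C)(C)[N+]#[C-] | starting material
12 | N,N'-di-tert-butyl-1-[2,4-bis(methoxymethoxy)-3-(3-methylbut-2-enyl)phenyl]-2-[4-methoxy-2-(methoxymethoxy)phenyl]ethane-1,2-diimine (C=N geometry undefined) | COc1ccc(C(=NC(C)(C)C)C(=NC(C)(C)C)c2ccc(OCOC)c(CC=C(C)C)c2OCOC)c(OCOC)c1 | intermediate
13 | 1-[2,4-bis(methoxymethoxy)-3-(3-methylbut-2-enyl)phenyl]-2-[4-methoxy-2-(methoxymethoxy)phenyl]ethane-1,2-dione | COc1ccc(C(=O)C(=O)c2ccc(OCOC)c(CC=C(C)C)c2OCOC)c(OCOC)c1 | intermediate
14 | licoagrodione | COc1ccc(C(=O)C(=O)c2ccc(O)c(CC=C(C)C)c2O)c(O)c1 | target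

**Step count and risks**

Total step count: 7. Longest linear sequence: 6 steps (steps 1, 2, 4, 5, 6, 7 from resorcinol).

Steps most likely to fail:

1. Step 5. Transmetallation may overtake the second insertion (mono-insertion or direct biaryl coupling), an ethyl group or a β-hydride may be delivered from aluminium instead of the aryl group, oxidative addition to the electron-rich ortho-substituted bromide may be slow, and the aluminium bromide formed may attack MOM ethers at 90 °C. The fallback sets out from 9 (with 8 as partner) and returns at 13. Aryllithium 9, made as in step 4 but not aluminated, is added at −78 °C to 1,4-dimethylpiperazine-2,3-dione (commercial, CN1CCN(C)C(=O)C1=O) to give the stable tetrahedral mono-adduct lithium 2-[2,4-bis(methoxymethoxy)-3-(3-methylbut-2-enyl)phenyl]-1,4-dimethyl-3-oxopiperazin-2-olate F1. Separately, bromine–lithium exchange on 8 (n-BuLi, THF, −78 °C) gives 4-methoxy-2-(methoxymethoxy)phenyllithium F2, which is added to F1 with warming to 0 °C to form the bis-adduct dilithium 2-[2,4-bis(methoxymethoxy)-3-(3-methylbut-2-enyl)phenyl]-3-[4-methoxy-2-(methoxymethoxy)phenyl]-1,4-dimethylpiperazine-2,3-diolate F3. A brief quench with cold dilute aqueous HCl should release diketone 13, which continues with step 7. This is the known sequential addition of two different aryllithiums to the cyclic oxamide; the same three bonds are formed, with the two carbonyl carbons coming from the oxamide instead of the isocyanide.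

2. Step 4. Deprotonation may occur at the benzylic–allylic CH2 of the prenyl group instead of at C4, or the aryllithium may take a proton from that position before it is aluminated. The fallback sets out from 2 and returns at 9, fixing the metal position with a halogen. Bromination of 2 (N-bromosuccinimide, MeCN, 0 °C) should give 1-bromo-2,4-bis(methoxymethoxy)benzene F4. Lithium 2,2,6,6-tetramethylpiperidide (THF, −78 °C) deprotonates between the two OMOM groups to give 3-bromo-2,6-bis(methoxymethoxy)phenyllithium F5. CuI converts this into 3-bromo-2,6-bis(methoxymethoxy)phenylcopper F6, which is prenylated with 3 to give 1-bromo-2,4-bis(methoxymethoxy)-3-(3-methylbut-2-enyl)benzene F7. Bromine–lithium exchange on F7 (n-BuLi, THF, −78 °C) then delivers 9 regiospecifically, and alumination proceeds as in step 4.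

3. Step 7. Protic acid may add the neighbouring phenol (chroman formation), HCl or methanol across the prenyl double bond while the MOM groups are being removed. The fallback sets out from 13 and returns at 14 without Brønsted acid. Trimethylsilyl triflate and 2,2'-bipyridyl (CH2Cl2, 0 °C) should exchange the three aryl MOM ethers for silyl ethers, giving 1-[3-(3-methylbut-2-enyl)-2,4-bis(trimethylsilyloxy)phenyl]-2-[4-methoxy-2-(trimethylsilyloxy)phenyl]ethane-1,2-dione F8. Neutral hydrolysis (water, THF, rt) then frees the three phenols to give 14.

**Further compounds**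

F1 | step 5 | lithium 2-[2,4-bis(methoxymethoxy)-3-(3-methylbut-2-enyl)phenyl]-1,4-dimethyl-3-oxopiperazin-2-olate (racemic) | [Li]OC1(c2ccc(OCOC)c(CC=C(C)C)c2OCOC)N(C)CCN(C)C1=O
F2 | step 5 | 4-methoxy-2-(methoxymethoxy)phenyllithium | [Li]c1ccc(OC)cc1OCOC
F3 | step 5 | dilithium 2-[2,4-bis(methoxymethoxy)-3-(3-methylbut-2-enyl)phenyl]-3-[4-methoxy-2-(methoxymethoxy)phenyl]-1,4-dimethylpiperazine-2,3-diolate (diastereomer mixture, both centres lost on hydrolysis) | [Li]OC1(c2ccc(OC)cc2OCOC)N(C)CCN(C)C1(O[Li])c1ccc(OCOC)c(CC=C(C)C)c1OCOC
F4 | step 4 | 1-bromo-2,4-bis(methoxymethoxy)benzene | COCOc1ccc(Br)c(OCOC)c1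
F5 | step 4 | 3-bromo-2,6-bis(methoxymethoxy)phenyllithium | [Li]c1c(OCOC)ccc(Br)c1OCOC
F6 | step 4 | 3-bromo-2,6-bis(methoxymethoxy)phenylcopper | [Cu]c1c(OCOC)ccc(Br)c1OCOC
F7 | step 4 | 1-bromo-2,4-bis(methoxymethoxy)-3-(3-methylbut-2-enyl)benzene | COCOc1ccc(Br)c(OCOC)c1CC=C(C)C
F8 | step 7 | 1-[3-(3-methylbut-2-enyl)-2,4-bis(trimethylsilyloxy)phenyl]-2-[4-methoxy-2-(trimethylsilyloxy)phenyl]ethane-1,2-dione | COc1ccc(C(=O)C(=O)c2ccc(O[Si](C)(C)C)c(CC=C(C)C)c2O[Si](C)(C)C)c(O[Si](C)(C)C)c1
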